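**Retrosynthetic overview**

- Feature: the only stereocentre is the benzylic carbon C1 of the propyl chain, bonded to the ester oxygen, to the 3,4,5-trimethoxyphenyl ring (ring A, the only ring, bought intact) and to an ethyl group. If the ethyl is read as a hydrogenated vinyl, C1–O becomes the branched position of an aryl-substituted allyl system.
- Last disconnection: hydrogenation of that vinyl group, so the target comes from the (S)-1-arylprop-2-enyl ester.
- Key disconnection: the benzylic C1–O bond, made from the linear (E)-cinnamyl methyl carbonate and the free Z,Z-diester acid by iridium–phosphoramidite branched-selective allylic esterification.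
- The acid comes from tert-butyl (Z)-2-(hydroxymethyl)but-2-enoate and angelic acid; the hydroxy ester comes from tert-butyl but-2-ynoate by syn hydroalumination and capture with formaldehyde; the carbonate comes from 3,4,5-trimethoxycinnamic acid.
- No ring is formed at any stage.

Key step: step 8

Assumption: the carboxylate is taken to attack the same allyl face as amine and phenoxide nucleophiles do with this ligand family, so the (Sa,S,S)-phosphoramidite is chosen for the S ester; if the R ester were to form, the mirror-image ligand would be used.

**Route**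

Step 1
Reactants: 1 but-2-ynoic acid
Product: 2 tert-butyl but-2-ynoate
Conditions: t-BuOC(=NH)CCl3 (2 equiv), BF3·OEt2 (cat.), CH2Cl2/cyclohexane, rt
Reagents that add atoms: tert-butyl 2,2,2-trichloroacetimidate, CC(C)(C)OC(=N)C(Cl)(Cl)Cl
Why: Acid-catalysed O-alkylation of a carboxylic acid by a trichloroacetimidate (tert-butyl ester formation) leaves the ynoate untouched and installs an ester that resists 1,2-reduction in step 2 and is later removed by acid alone.

Step 2
Reactants: 2 tert-butyl but-2-ynoate
Product: 4 tert-butyl (Z)-2-(hydroxymethyl)but-2-enoate, via α-alumino enoate 3 (not isolated)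
Conditions: i-Bu2AlH, NMO, THF, 0 °C; then monomeric CH2O (from cracked paraformaldehyde) in THF, 0 °C to rt; aqueous potassium sodium tartrate
Reagents that add atoms: formaldehyde, C=O; diisobutylaluminium hydride, CC(C)C[AlH]CC(C)C (its aluminium is carried only by intermediate 3)
Why: Conjugate syn hydroalumination of the ynoate by the i-Bu2AlH·NMO complex puts H on C3 and Al on C2, and the α-alumino enoate is captured by formaldehyde at C2 with retention (vinylalumination, a reductive Morita–Baylis–Hillman-type aldol), so the C4 methyl should end up cis to the ester, which is the Z alkene.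

Step 3
Reactants: 4 tert-butyl (Z)-2-(hydroxymethyl)but-2-enoate, 5 angelic acid
Product: 7 tert-butyl (Z)-2-{[(Z)-2-methylbut-2-enoyl]oxymethyl}but-2-enoate, via mixed anhydride 6 (not isolated)
Conditions: 5, 2,4,6-Cl3C6H2COCl, Et3N, toluene, rt; then 4, toluene, 80 °C (no DMAP)
Reagents that add atoms: 2,4,6-trichlorobenzoyl chloride, O=C(Cl)c1c(Cl)cc(Cl)cc1Cl (its atoms stay only in intermediate 6)
Why: Yamaguchi-type mixed-anhydride esterification without a nucleophilic catalyst acylates the primary alcohol at the angeloyl carbonyl, because the trichlorobenzoyl carbonyl is shielded by two ortho chlorines, and it avoids the conjugate-addition pathway by which DMAP isomerises angelates to tiglates.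

Step 4
Reactants: 7 tert-butyl (Z)-2-{[(Z)-2-methylbut-2-enoyl]oxymethyl}but-2-enoate
Product: 8 (Z)-2-{[(Z)-2-methylbut-2-enoyl]oxymethyl}but-2-enoic acid
Conditions: TFA/CH2Cl2 (1:4), 0 °C to rt
Reagents that add atoms: none
Why: Acidolysis of the tert-butyl ester with loss of isobutene frees the acid, while the primary allylic angelate sits on an electron-poor alkene and should not ionise, and no base or nucleophile is present that could isomerise either Z enoate.

Step 5
Reactants: 9 (E)-3,4,5-trimethoxycinnamic acid
Product: 10 methyl (E)-3-(3,4,5-trimethoxyphenyl)prop-2-enoate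
Conditions: MeOH, H2SO4 (cat.), reflux
Reagents that add atoms: methanol, CO
Why: Fischer esterification driven by excess methanol should give the methyl ester without touching the E alkene or the aryl ethers.

Step 6
Reactants: 10 methyl (E)-3-(3,4,5-trimethoxyphenyl)prop-2-enoate
Product: 11 (E)-3-(3,4,5-trimethoxyphenyl)prop-2-en-1-ol
Conditions: i-Bu2AlH (2.3 equiv), CH2Cl2, −78 to 0 °C; aqueous potassium sodium tartrate
Reagents that add atoms: none
Why: 1,2-Reduction of a cinnamate ester by i-Bu2AlH gives the allylic alcohol with the E alkene retained.

Step 7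
Reactants: 11 (E)-3-(3,4,5-trimethoxyphenyl)prop-2-en-1-ol
Product: 12 methyl (E)-3-(3,4,5-trimethoxyphenyl)prop-2-enyl carbonate
Conditions: ClCO2Me, pyridine, CH2Cl2, 0 °C
Reagents that add atoms: methyl chloroformate, COC(=O)Cl
Why: O-Acylation of the primary allylic alcohol with a chloroformate gives the linear carbonate, whose leaving group breaks down to CO2 and methoxide in step 8.

Step 8
Reactants: 8 (Z)-2-{[(Z)-2-methylbut-2-enoyl]oxymethyl}but-2-enoic acid, 12 methyl (E)-3-(3,4,5-trimethoxyphenyl)prop-2-enyl carbonate
Product: 13 (S)-1-(3,4,5-trimethoxyphenyl)prop-2-enyl (Z)-2-{[(Z)-2-methylbut-2-enoyl]oxymethyl}but-2-enoate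
Conditions: [Ir(cod)Cl]2 (2 mol%), (Sa,S,S)-O,O'-(1,1'-binaphthalene-2,2'-diyl) N,N-bis(1-phenylethyl)phosphoramidite (4 mol%), TBD (8 mol%), THF, rt (catalyst activation); then 12, then 8 (1.3 equiv) added slowly, THF, rt, argon; stopped when 12 is consumed
Reagents that add atoms: none
Why: The cyclometalated monovalent iridium–phosphoramidite complex ionises carbonate 12 with loss of CO2 and methoxide, which deprotonates acid 8, and the resulting carboxylate attacks the cationic allyl complex of trivalent iridium at the aryl-bearing terminus from the face opposite the metal. The closest known reaction type is the iridium–phosphoramidite branched-selective enantioselective allylic substitution of cinnamyl carbonates by carboxylate, phenoxide and amine nucleophiles. No ring is closed; the single new stereocentre, the benzylic C–O carbon, is set by the catalyst, whose ligand configuration fixes which face of the allyl ligand is open to the nucleophile, the (Sa,S,S) ligand being expected to give S. Branched-over-linear selectivity is needed and is secured by the catalyst together with the para-methoxy group of ring A, which stabilises positive charge at the benzylic terminus. Chemoselectivity is needed as well: the allylic angelate inside 8 is a 2-substituted allyl ester that this catalyst ionises poorly, and the medium stays a weakly acidic carboxylic acid/carboxylate buffer in which neither Z enoate should isomerise. The run is ended as soon as 12 is consumed so that the branched ester is not re-ionised and drained to the linear isomer.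

Step 9
Reactants: 13 (S)-1-(3,4,5-trimethoxyphenyl)prop-2-enyl (Z)-2-{[(Z)-2-methylbut-2-enoyl]oxymethyl}but-2-enoate
Product: 14 (S)-1-(3,4,5-trimethoxyphenyl)propyl (Z)-2-{[(Z)-2-methylbut-2-enoyl]oxymethyl}but-2-enoate
Conditions: H2 (1 atm), RhCl(PPh3)3 (5 mol%), toluene, rt
Reagents that add atoms: none
Why: Homogeneous hydrogenation with RhCl(PPh3)3 reduces a monosubstituted alkene far faster than trisubstituted, electron-poor enoates and does not hydrogenolyse benzylic esters, so only the vinyl group should become ethyl and the stereocentre is not touched.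

**Compound list**

1 | but-2-ynoic acid | CC#CC(=O)O | starting material
2 | tert-butyl but-2-ynoate | CC#CC(=O)OC(C)(C)C | intermediate
3 | tert-butyl (E)-2-(diisobutylalumanyl)but-2-enoate | C/C=C(/[Al](CC(C)C)CC(C)C)C(=O)OC(C)(C)C | intermediate
4 | tert-butyl (Z)-2-(hydroxymethyl)but-2-enoate | C/C=C(/CO)C(=O)OC(C)(C)C | intermediate
5 | angelic acid, (Z)-2-methylbut-2-enoic acid | C/C=C(/C)C(=O)O | starting material
6 | (Z)-2-methylbut-2-enoic 2,4,6-trichlorobenzoic anhydride | C/C=C(/C)C(=O)OC(=O)c1c(Cl)cc(Cl)cc1Cl | intermediate
7 | tert-butyl (Z)-2-{[(Z)-2-methylbut-2-enoyl]oxymethyl}but-2-enoate | C/C=C(/C)C(=O)OC/C(=C/C)C(=O)OC(C)(C)C | intermediate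
8 | (Z)-2-{[(Z)-2-methylbut-2-enoyl]oxymethyl}but-2-enoic acid | C/C=C(/C)C(=O)OC/C(=C/C)C(=O)O | intermediate
9 | (E)-3,4,5-trimethoxycinnamic acid | COc1cc(/C=C/C(=O)O)cc(OC)c1OC | starting material
10 | methyl (E)-3-(3,4,5-trimethoxyphenyl)prop-2-enoate | COC(=O)/C=C/c1cc(OC)c(OC)c(OC)c1 | intermediate
11 | (E)-3-(3,4,5-trimethoxyphenyl)prop-2-en-1-ol | OC/C=C/c1cc(OC)c(OC)c(OC)c1 | intermediate
12 | methyl (E)-3-(3,4,5-trimethoxyphenyl)prop-2-enyl carbonate | COC(=O)OC/C=C/c1cc(OC)c(OC)c(OC)c1 | intermediate
13 | (S)-1-(3,4,5-trimethoxyphenyl)prop-2-enyl (Z)-2-{[(Z)-2-methylbut-2-enoyl]oxymethyl}but-2-enoate | C/C=C(/C)C(=O)OC/C(=C/C)C(=O)O[C@@H](C=C)c1cc(OC)c(OC)c(OC)c1 | intermediate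
14 | (S)-1-(3,4,5-trimethoxyphenyl)propyl (Z)-2-{[(Z)-2-methylbut-2-enoyl]oxymethyl}but-2-enoate | C/C=C(/C)C(=O)OC/C(=C/C)C(=O)O[C@@H](CC)c1cc(OC)c(OC)c(OC)c1 | target

**Step count**

Total steps: 9. Longest linear sequence: 6 steps (steps 1, 2, 3, 4, 8, 9, from but-2-ynoic acid).

**Steps most likely to fail**

Step 8. The hindered, weakly nucleophilic carboxylate may attack slowly, so that the electron-rich branched ester is re-ionised by the catalyst and drifts to the linear isomer with loss of enantiopurity. The fallback sets the stereocentre by ketone reduction and forms the ester by acylation; it sets out from acid 8 and comes back to the route at target 14, bypassing 13 and step 9. Bought 1-(3,4,5-trimethoxyphenyl)propan-1-one F1 would be reduced with BH3·SMe2 and (R)-2-methyl-CBS-oxazaborolidine (cat.) in THF at −20 °C (Corey–Bakshi–Shibata reduction) to (S)-1-(3,4,5-trimethoxyphenyl)propan-1-ol F2. Acid 8 would be converted with 2,4,6-trichlorobenzoyl chloride and Et3N in toluene into (Z)-2-{[(Z)-2-methylbut-2-enoyl]oxymethyl}but-2-enoic 2,4,6-trichlorobenzoic anhydride F3. F3 would then acylate F2 in toluene at 60–80 °C without DMAP, with retention at the carbinol carbon, to give 14.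

Step 2. The α-alumino enoate may equilibrate through its aluminium allenolate and erode the Z geometry, the ester may undergo 1,2-reduction, or gaseous formaldehyde may be captured inefficiently. The fallback replaces the aluminium route by a tin–iodine–palladium sequence; it sets out from ynoate 2 and comes back at hydroxy ester 4. Syn hydrostannation of 2 with Bu3SnH and Pd(PPh3)4 (cat.) in THF would give tert-butyl (E)-2-(tributylstannyl)but-2-enoate F4, with tin at C2. Iododestannylation with I2 in CH2Cl2 at 0 °C, with retention, would give tert-butyl (E)-2-iodobut-2-enoate F5, in which the methyl is cis to the ester. Stille coupling of F5 with (tributylstannyl)methanol and Pd(PPh3)4 in dioxane at 80 °C, by way of zerovalent palladium and with retention of alkene geometry, would give 4.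

Step 9. The rhodium hydride may move the terminal double bond into conjugation with ring A to give an enol ester, or the catalyst may ionise the allylic benzylic ester. The fallback is a metal-free transfer of H2; it sets out from 13 and comes back at 14. Diimide generated in the flask from 2-nitrobenzenesulfonyl hydrazide and Et3N in CH2Cl2 at rt delivers H2 by a concerted syn transfer, which is much faster for the unhindered monosubstituted alkene than for the two trisubstituted enoates and cannot cleave or ionise the benzylic C–O bond.

**Further compounds**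

F1 | step 8 | 1-(3,4,5-trimethoxyphenyl)propan-1-one (bought) | CCC(=O)c1cc(OC)c(OC)c(OC)c1
F2 | step 8 | (S)-1-(3,4,5-trimethoxyphenyl)propan-1-ol | CC[C@H](O)c1cc(OC)c(OC)c(OC)c1
F3 | step 8 | (Z)-2-{[(Z)-2-methylbut-2-enoyl]oxymethyl}but-2-enoic 2,4,6-trichlorobenzoic anhydride | C/C=C(/C)C(=O)OC/C(=C/C)C(=O)OC(=O)c1c(Cl)cc(Cl)cc1Cl
F4 | step 2 | tert-butyl (E)-2-(tributylstannyl)but-2-enoate | C/C=C(/[Sn](CCCC)(CCCC)CCCC)C(=O)OC(C)(C)C
F5 | step 2 | tert-butyl (E)-2-iodobut-2-enoate | C/C=C(/I)C(=O)OC(C)(C)C
F0 | step 9 | none | none
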